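**Two flasks.** The north-west flask, the one asked about, starts at [substrate] = 1 M and [catalyst] = 2 mM. The east flask looks nearly the same: its catalyst is equal at 2 mM, but it holds less substrate, [substrate] = 0.67 M.

| flask | substrate | catalyst | remark | time |
|---|---|---|---|---|
| north-west | 1 M | 2 mM | the very flask that is asked about, followed so far |  |
| east | 0.67 M | 2 mM | run made earlier |  |
| flask | 1.0 M | 2.0 mM |  | 12 h |

| north-west: time / min | north-west: target / % | east: time / h | east: target / % |
|---|---|---|---|
| 5.00 | 32.8 | 1.00 | 98.7 |
| 15.0 | 69.3 | 3.00 | 101.0 |
| 25.0 | 86.0 | 6.00 | 99.9 |
| 40.0 | 95.4 | 8.00 | 100.0 |
| 60.0 | 100.1 | 12.0 | 100.5 |

(readings scatter by 0.5 percentage points)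

- the earlier runs were read with a standard deviation of 0.5 percentage points
- on the list of suspects stand: substrate + catalyst -> catalyst + target
- the reaction counts as stopped when no species that holds the substrate changes by six tenths of a point or more over the second half of the time

1. at 12 h, what has stopped the reaction, if anything has (all of the substrate has reacted / no working catalyst is left / it is still moving)
2. target at 12 h, in percent of the substrate charged

**Fraction left.** I follow the substrate not yet turned into target. At 25.0 min the north-west reading leaves 14.0%, which is 2.84 halvings. Read from this scattered point, the pseudo-first-order half-life, the time in which the fraction left halves, is 8.81 min. At 40.0 min it predicts 4.30% left, and the reading leaves 4.60%.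

**East compared.** For the east flask at 1.00 h, the same half-life predicts 0.891% left. The reading leaves 1.30%, a gap within about one scatter of 0.5 percentage points, so at this one reading the smaller charge shows no change in the fraction left beyond the scatter. I expect both flasks to end alike because 12 h is far longer than this half-life: it holds 81.7 halvings. The east target still reads 100.5% at 12.0 h.

**The forecast.** It says all of the substrate has reacted, with target at 100%: “the substrate is simply used up”. My count of halvings commits me to the same.

    substrate + catalyst → catalyst + target (k = 39.4 L mol⁻¹ min⁻¹)

**Flask result.** The north-west flask gives all of the substrate has reacted, with target at 100%, and the asked 12 h is far longer than the half-life of substrate by this step alone with the other concentrations as charged, 8.80 min, while at 12.0 h catalyst stands at 100% of its charge. My 8.81 min gives 8.17 halvings by 1.20 h, or 0.347% left, where the flask holds 0.344%; the same flask left until 8.0 h gets 54.5 halvings and holds substrate at 0%.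

The data were generated by integration with constants of no real substance; the scatter is artificial.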